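**Retrosynthetic overview**
- The target comes from global O-debenzylation of its bis(benzyl ether); the carbinol centre comes from a reagent-controlled (CBS) reduction of a trans-3-aroyl-4-benzyl-tetrahydrofuran.
- That ketone comes from radical denitration of a trans-3-aroyl-4-(α-nitrobenzyl)tetrahydrofuran, in which the nitro group only served as activator.
- Key step: the tetrahydrofuran (the only non-aromatic ring) is closed at the C3–C4 bond by an organocatalytic intramolecular Michael addition of an aryl ketone to a tethered α-aryl nitroalkene.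
- The open-chain keto nitroalkene is joined by an oxa-Michael addition of a nitroallyl alcohol to an aryl vinyl ketone (three steps from vanillin).
- The nitroallyl alcohol comes from Henry condensation of an arylnitromethane (two steps from 4-bromo-2-methoxyphenol) with TBSOCH2CHO (two steps from cis-butenediol).

Assumption: simple commercial reagents that are incorporated in one step (BnBr, vinylmagnesium bromide, TBSCl, nitromethane, acrolein and the like) are treated as reagents and are not numbered.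

**Route**

Step 1
Reactants: 1 vanillin (4-hydroxy-3-methoxybenzaldehyde)
Product: 2 4-(benzyloxy)-3-methoxybenzaldehyde
Conditions: BnBr, K2CO3, DMF, 60 °C
Reagents that add atoms: benzyl bromide BrCc1ccccc1
Why: Williamson ether synthesis (SN2 of the phenoxide) installs a phenol protecting group that survives every step up to the final hydrogenolysis.

Step 2
Reactants: 2 4-(benzyloxy)-3-methoxybenzaldehyde
Product: 3 rac-1-[4-(benzyloxy)-3-methoxyphenyl]prop-2-en-1-ol
Conditions: CH2=CHMgBr, THF, 0 °C; aq NH4Cl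
Reagents that add atoms: vinylmagnesium bromide C=C[Mg]Br
Why: Grignard 1,2-addition to the aldehyde; the racemic carbinol centre is destroyed in the next step.

Step 3
Reactants: 3 rac-1-[4-(benzyloxy)-3-methoxyphenyl]prop-2-en-1-ol
Product: 4 1-[4-(benzyloxy)-3-methoxyphenyl]prop-2-en-1-one
Conditions: activated MnO2, CH2Cl2, rt (used at once)
Reagents that add atoms: none
Why: MnO2 oxidation of a benzylic-allylic alcohol gives the aryl vinyl ketone without touching the benzyl ether.

Step 4
Reactants: 5 (Z)-but-2-ene-1,4-diol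
Product: 6 (Z)-1,4-bis[(tert-butyldimethylsilyl)oxy]but-2-ene
Conditions: TBSCl (2.2 equiv), imidazole, DMF, rt
Reagents that add atoms: tert-butyldimethylsilyl chloride CC(C)(C)[Si](C)(C)Cl
Why: standard silylation of both primary alcohols.

Step 5
Reactants: 6 (Z)-1,4-bis[(tert-butyldimethylsilyl)oxy]but-2-ene
Product: 7 2-[(tert-butyldimethylsilyl)oxy]acetaldehyde (two molecules per molecule of 6)
Conditions: O3, CH2Cl2, −78 °C; then Me2S, −78 °C to rt
Reagents that add atoms: ozone [O-][O+]=O
Why: ozonolysis of the symmetric alkene with reductive work-up delivers two equivalents of the protected glycolaldehyde.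

Step 6
Reactants: 8 4-bromo-2-methoxyphenol
Product: 9 1-(benzyloxy)-4-bromo-2-methoxybenzene
Conditions: BnBr, K2CO3, DMF, 60 °C
Reagents that add atoms: benzyl bromide BrCc1ccccc1
Why: Williamson ether synthesis, as in step 1.

Step 7
Reactants: 9 1-(benzyloxy)-4-bromo-2-methoxybenzene
Product: 10 1-(benzyloxy)-2-methoxy-4-(nitromethyl)benzene
Conditions: MeNO2 (solvent), Pd2(dba)3 (2.5 mol %), XPhos (6 mol %), Cs2CO3 (1.1 equiv), 3 Å MS, 50 °C; aq NH4Cl
Reagents that add atoms: nitromethane C[N+](=O)[O-]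
Why: Pd/XPhos-catalysed cross-coupling of the aryl bromide with the nitromethane anion (α-arylation of a nitronate); the large excess of nitromethane suppresses diarylation.

Step 8
Reactants: 10 1-(benzyloxy)-2-methoxy-4-(nitromethyl)benzene; 7 2-[(tert-butyldimethylsilyl)oxy]acetaldehyde
Product: 13 (E)-tert-butyl{[3-(4-benzyloxy-3-methoxyphenyl)-3-nitroprop-2-en-1-yl]oxy}dimethylsilane, via nitroaldol adduct 11 (not isolated), via nitroaldol mesylate 12 (not isolated)
Conditions: TMG (10 mol %), THF, 0 °C; then MsCl, Et3N, CH2Cl2, −20 to 0 °C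
Reagents that add atoms: none
Why: Henry (nitroaldol) addition followed by E1cB elimination of the mesylate gives the conjugated nitroalkene, with the E isomer (CH2O trans to NO2) thermodynamically preferred; no stereocentre is kept.

Step 9
Reactants: 13 (E)-tert-butyl{[3-(4-benzyloxy-3-methoxyphenyl)-3-nitroprop-2-en-1-yl]oxy}dimethylsilane
Product: 14 (E)-3-[4-(benzyloxy)-3-methoxyphenyl]-3-nitroprop-2-en-1-ol
Conditions: CSA (10 mol %), MeOH, 0 °C to rt
Reagents that add atoms: none
Why: acid-catalysed methanolysis of the primary silyl ether; fluoride or base is avoided because it would add to or deconjugate the nitroalkene.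

Step 10
Reactants: 14 (E)-3-[4-(benzyloxy)-3-methoxyphenyl]-3-nitroprop-2-en-1-ol; 4 1-[4-(benzyloxy)-3-methoxyphenyl]prop-2-en-1-one
Product: 15 1-[4-(benzyloxy)-3-methoxyphenyl]-3-{[(E)-3-(4-benzyloxy-3-methoxyphenyl)-3-nitroprop-2-en-1-yl]oxy}propan-1-one
Conditions: Tf2NH (10 mol %), 4 (1.5 equiv), CH2Cl2, 0 °C to rt
Reagents that add atoms: none
Why: Brønsted acid-catalysed oxa-Michael addition of the primary alcohol to the protonated aryl vinyl ketone; acid leaves the nitroalkene untouched, whereas base would attack it and reverse the addition.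

Step 11
Reactants: 15 1-[4-(benzyloxy)-3-methoxyphenyl]-3-{[(E)-3-(4-benzyloxy-3-methoxyphenyl)-3-nitroprop-2-en-1-yl]oxy}propan-1-one
Product: 16 {(3R,4S)-4-[(4-benzyloxy-3-methoxyphenyl)(nitro)methyl]oxolan-3-yl}[4-(benzyloxy)-3-methoxyphenyl]methanone (3,4-trans; epimer mixture at the nitro-bearing carbon)
Conditions: 1-[(1S,2S)-2-aminocyclohexyl]-3-[3,5-bis(trifluoromethyl)phenyl]thiourea (20 mol %), PhCO2H (20 mol %), toluene, 40 °C
Reagents that add atoms: none
Why: intramolecular Michael addition (5-exo-trig) under primary amine-thiourea catalysis, in which the ketone reacts through its enamine while the thiourea binds the nitro group and exposes one face of the nitroalkene β-carbon, so that this ring carbon is set by the catalyst and the α-keto ring carbon equilibrates through the same enamine to the more stable 3,4-trans arrangement.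

Step 12
Reactants: 16 {(3R,4S)-4-[(4-benzyloxy-3-methoxyphenyl)(nitro)methyl]oxolan-3-yl}[4-(benzyloxy)-3-methoxyphenyl]methanone
Product: 17 {(3R,4R)-4-[4-(benzyloxy)-3-methoxybenzyl]oxolan-3-yl}[4-(benzyloxy)-3-methoxyphenyl]methanone
Conditions: Bu3SnH (2 equiv), AIBN (0.3 equiv), toluene, 100 °C
Reagents that add atoms: none
Why: radical denitration of a secondary benzylic nitro compound removes the activating group and its stereorandom centre; the radical sits only on the benzylic carbon, so both ring stereocentres are untouched (the descriptor at the benzyl-bearing carbon changes from S to R only through CIP priorities).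

Step 13
Reactants: 17 {(3R,4R)-4-[4-(benzyloxy)-3-methoxybenzyl]oxolan-3-yl}[4-(benzyloxy)-3-methoxyphenyl]methanone
Product: 18 (R)-[4-(benzyloxy)-3-methoxyphenyl]{(3R,4R)-4-[4-(benzyloxy)-3-methoxybenzyl]oxolan-3-yl}methanol
Conditions: (S)-2-methyl-CBS-oxazaborolidine (20 mol %), BH3·SMe2 (1.2 equiv), THF, −20 °C; MeOH then aq work-up
Reagents that add atoms: none
Why: Corey-Bakshi-Shibata reduction with the aryl group as the large substituent gives the (R)-carbinol (as acetophenone gives (R)-1-phenylethanol with the (S)-catalyst), with reagent control chosen to override the opposite Felkin-Anh preference of the α-stereocentre.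

Step 14
Reactants: 18 (R)-[4-(benzyloxy)-3-methoxyphenyl]{(3R,4R)-4-[4-(benzyloxy)-3-methoxybenzyl]oxolan-3-yl}methanol
Product: 19 (R)-(4-hydroxy-3-methoxyphenyl)[(3R,4R)-4-(4-hydroxy-3-methoxybenzyl)oxolan-3-yl]methanol (target)
Conditions: H2 (1 atm), 10% Pd/C, EtOAc, rt, stopped at complete O-debenzylation
Reagents that add atoms: none
Why: hydrogenolysis of the two aryl benzyl ethers in neutral solvent is much faster than C–O hydrogenolysis of the secondary benzylic alcohol, and no stereocentre is involved.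

**Compound list**
1 | vanillin (4-hydroxy-3-methoxybenzaldehyde) | COc1cc(C=O)ccc1O | starting material
2 | 4-(benzyloxy)-3-methoxybenzaldehyde | COc1cc(C=O)ccc1OCc1ccccc1 | intermediate
3 | rac-1-[4-(benzyloxy)-3-methoxyphenyl]prop-2-en-1-ol | COc1cc(C(O)C=C)ccc1OCc1ccccc1 | intermediate
4 | 1-[4-(benzyloxy)-3-methoxyphenyl]prop-2-en-1-one | COc1cc(C(=O)C=C)ccc1OCc1ccccc1 | intermediate
5 | (Z)-but-2-ene-1,4-diol | OC/C=C\CO | starting material
6 | (Z)-1,4-bis[(tert-butyldimethylsilyl)oxy]but-2-ene | CC(C)(C)[Si](C)(C)OC/C=C\CO[Si](C)(C)C(C)(C)C | intermediate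
7 | 2-[(tert-butyldimethylsilyl)oxy]acetaldehyde | CC(C)(C)[Si](C)(C)OCC=O | intermediate
8 | 4-bromo-2-methoxyphenol | COc1cc(Br)ccc1O | starting material
9 | 1-(benzyloxy)-4-bromo-2-methoxybenzene | COc1cc(Br)ccc1OCc1ccccc1 | intermediate
10 | 1-(benzyloxy)-2-methoxy-4-(nitromethyl)benzene | COc1cc(C[N+](=O)[O-])ccc1OCc1ccccc1 | intermediate
11 | 1-[4-(benzyloxy)-3-methoxyphenyl]-3-[(tert-butyldimethylsilyl)oxy]-1-nitropropan-2-ol (diastereomer mixture, not isolated) | COc1cc(C([N+](=O)[O-])C(O)CO[Si](C)(C)C(C)(C)C)ccc1OCc1ccccc1 | intermediate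
12 | 1-[4-(benzyloxy)-3-methoxyphenyl]-3-[(tert-butyldimethylsilyl)oxy]-1-nitropropan-2-yl methanesulfonate (diastereomer mixture, not isolated) | COc1cc(C([N+](=O)[O-])C(OS(C)(=O)=O)CO[Si](C)(C)C(C)(C)C)ccc1OCc1ccccc1 | intermediate
13 | (E)-tert-butyl{[3-(4-benzyloxy-3-methoxyphenyl)-3-nitroprop-2-en-1-yl]oxy}dimethylsilane | COc1cc(/C(=C\CO[Si](C)(C)C(C)(C)C)[N+](=O)[O-])ccc1OCc1ccccc1 | intermediate
14 | (E)-3-[4-(benzyloxy)-3-methoxyphenyl]-3-nitroprop-2-en-1-ol | COc1cc(/C(=C\CO)[N+](=O)[O-])ccc1OCc1ccccc1 | intermediate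
15 | 1-[4-(benzyloxy)-3-methoxyphenyl]-3-{[(E)-3-(4-benzyloxy-3-methoxyphenyl)-3-nitroprop-2-en-1-yl]oxy}propan-1-one | COc1cc(/C(=C\COCCC(=O)c2ccc(OCc3ccccc3)c(OC)c2)[N+](=O)[O-])ccc1OCc1ccccc1 | intermediate
16 | {(3R,4S)-4-[(4-benzyloxy-3-methoxyphenyl)(nitro)methyl]oxolan-3-yl}[4-(benzyloxy)-3-methoxyphenyl]methanone (3,4-trans; epimers at the nitro carbon) | COc1cc(C([N+](=O)[O-])[C@H]2COC[C@@H]2C(=O)c2ccc(OCc3ccccc3)c(OC)c2)ccc1OCc1ccccc1 | intermediate
17 | {(3R,4R)-4-[4-(benzyloxy)-3-methoxybenzyl]oxolan-3-yl}[4-(benzyloxy)-3-methoxyphenyl]methanone | COc1cc(C[C@H]2COC[C@@H]2C(=O)c2ccc(OCc3ccccc3)c(OC)c2)ccc1OCc1ccccc1 | intermediate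
18 | (R)-[4-(benzyloxy)-3-methoxyphenyl]{(3R,4R)-4-[4-(benzyloxy)-3-methoxybenzyl]oxolan-3-yl}methanol | COc1cc(C[C@H]2COC[C@@H]2[C@@H](O)c2ccc(OCc3ccccc3)c(OC)c2)ccc1OCc1ccccc1 | intermediate
19 | (R)-(4-hydroxy-3-methoxyphenyl)[(3R,4R)-4-(4-hydroxy-3-methoxybenzyl)oxolan-3-yl]methanol | COc1cc(C[C@H]2COC[C@@H]2[C@@H](O)c2ccc(O)c(OC)c2)ccc1O | target

**Totals and risks**

Total step count: 14. Longest linear sequence: 9 steps (8 to 19 through steps 6–14; equally 5 to 19 through steps 4, 5, 8–14). The vanillin branch (steps 1–3) joins at step 10.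

Three steps most likely to fail:

1. Step 11 (the ring-closing Michael addition). Enamine formation from an α-substituted, electron-rich aryl ketone is slow, the trisubstituted nitroalkene is a hindered acceptor, and the β-alkoxy ketone can revert to 4 and 14. The facial sense is assigned only by analogy with intermolecular ketone/nitroalkene additions of this catalyst class and must be confirmed on 17; the (1R,2R)-catalyst gives the antipode. Fallback, setting out from 14 (with 9 as aryl source) and coming back at 18: Tf2NH-catalysed oxa-Michael addition of 14 to acrolein gives 3-{[(E)-3-(4-benzyloxy-3-methoxyphenyl)-3-nitroprop-2-en-1-yl]oxy}propanal F1. (R)-α,α-Diphenylprolinol trimethylsilyl ether (10 mol %, PhCO2H, toluene) then closes the same C3–C4 bond through the far more readily formed aldehyde enamine, giving (3R,4S)-4-[(4-benzyloxy-3-methoxyphenyl)(nitro)methyl]oxolane-3-carbaldehyde F2. Bu3SnH/AIBN denitration gives (3R,4R)-4-[4-(benzyloxy)-3-methoxybenzyl]oxolane-3-carbaldehyde F3. [4-(Benzyloxy)-3-methoxyphenyl]magnesium bromide F4, made from 9 and Mg, adds to F3 (MgBr2·OEt2, CH2Cl2, −78 °C) under Felkin-Anh/β-chelate control, which here favours the required (R)-carbinol, to give 18; steps 10–13 are bypassed.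

2. Step 13 (CBS reduction). The α-branched aryl ketone is a demanding CBS substrate and the catalyst must work against the Felkin-Anh preference of the ring stereocentre, so the diastereomer ratio may be modest. Fallback, setting out from 17 and coming back at 18: L-Selectride (THF, −78 °C) reduces under substrate control to the carbinol epimer (S)-[4-(benzyloxy)-3-methoxyphenyl]{(3R,4R)-4-[4-(benzyloxy)-3-methoxybenzyl]oxolan-3-yl}methanol F5. Mitsunobu inversion (4-nitrobenzoic acid, PPh3, DIAD, toluene, −20 °C) gives (R)-[4-(benzyloxy)-3-methoxyphenyl]{(3R,4R)-4-[4-(benzyloxy)-3-methoxybenzyl]oxolan-3-yl}methyl 4-nitrobenzoate F6, and K2CO3/MeOH returns 18.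

3. Step 10 (oxa-Michael union). The nitro-substituted allylic alcohol is a weak nucleophile, the vinyl ketone polymerises easily, and the adduct can revert. Fallback, setting out from 4 (with 10) and coming back at 15: PMe3-catalysed oxa-Michael addition of the unhindered alcohol 2,2-dimethoxyethanol to 4 gives 1-[4-(benzyloxy)-3-methoxyphenyl]-3-(2,2-dimethoxyethoxy)propan-1-one F7. Aqueous TFA hydrolysis gives 2-{3-[4-(benzyloxy)-3-methoxyphenyl]-3-oxopropoxy}acetaldehyde F8. Henry addition of 10 (TMG cat.) gives 1-[4-(benzyloxy)-3-methoxyphenyl]-3-({3-[4-(benzyloxy)-3-methoxyphenyl]-3-nitro-2-hydroxypropyl}oxy)propan-1-one F9, which is converted in the same flask (MsCl, Et3N) to its methanesulfonate F10 and eliminated to 15. The fragment union then becomes the nitroaldol condensation instead of the ether formation.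

**Further compounds**
F1 | step 11 | 3-{[(E)-3-(4-benzyloxy-3-methoxyphenyl)-3-nitroprop-2-en-1-yl]oxy}propanal | COc1cc(/C(=C\COCCC=O)[N+](=O)[O-])ccc1OCc1ccccc1
F2 | step 11 | (3R,4S)-4-[(4-benzyloxy-3-methoxyphenyl)(nitro)methyl]oxolane-3-carbaldehyde | COc1cc(C([N+](=O)[O-])[C@H]2COC[C@@H]2C=O)ccc1OCc1ccccc1
F3 | step 11 | (3R,4R)-4-[4-(benzyloxy)-3-methoxybenzyl]oxolane-3-carbaldehyde | COc1cc(C[C@H]2COC[C@@H]2C=O)ccc1OCc1ccccc1
F4 | step 11 | [4-(benzyloxy)-3-methoxyphenyl]magnesium bromide | COc1cc([Mg]Br)ccc1OCc1ccccc1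
F5 | step 13 | (S)-[4-(benzyloxy)-3-methoxyphenyl]{(3R,4R)-4-[4-(benzyloxy)-3-methoxybenzyl]oxolan-3-yl}methanol | COc1cc(C[C@H]2COC[C@@H]2[C@H](O)c2ccc(OCc3ccccc3)c(OC)c2)ccc1OCc1ccccc1
F6 | step 13 | (R)-[4-(benzyloxy)-3-methoxyphenyl]{(3R,4R)-4-[4-(benzyloxy)-3-methoxybenzyl]oxolan-3-yl}methyl 4-nitrobenzoate | COc1cc(C[C@H]2COC[C@@H]2[C@@H](OC(=O)c2ccc(cc2)[N+](=O)[O-])c2ccc(OCc3ccccc3)c(OC)c2)ccc1OCc1ccccc1
F7 | step 10 | 1-[4-(benzyloxy)-3-methoxyphenyl]-3-(2,2-dimethoxyethoxy)propan-1-one | COC(COCCC(=O)c1ccc(OCc2ccccc2)c(OC)c1)OC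
F8 | step 10 | 2-{3-[4-(benzyloxy)-3-methoxyphenyl]-3-oxopropoxy}acetaldehyde | O=CCOCCC(=O)c1ccc(OCc2ccccc2)c(OC)c1
F9 | step 10 | 1-[4-(benzyloxy)-3-methoxyphenyl]-3-({3-[4-(benzyloxy)-3-methoxyphenyl]-3-nitro-2-hydroxypropyl}oxy)propan-1-one | COc1cc(C([N+](=O)[O-])C(O)COCCC(=O)c2ccc(OCc3ccccc3)c(OC)c2)ccc1OCc1ccccc1
F10 | step 10 | methanesulfonate of F9 at the secondary hydroxyl | COc1cc(C([N+](=O)[O-])C(OS(C)(=O)=O)COCCC(=O)c2ccc(OCc3ccccc3)c(OC)c2)ccc1OCc1ccccc1
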